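**Route in one sentence:** ring C is closed at the C4–C4a carbon–carbon bond by a 6-endo-dig hydroarylation of aryl ynoate 6, an ester of a salicylaldehyde whose formyl group is the latent C8 hydroxyl.

**Assumption:** compounds 1 and 5 are taken as catalogue chemicals; the target has no stereocentre and no configurationally stable axis, so no stereocontrol is needed.

## Structural features

The target is a neoflavone: a benzene ring A fused to an α-pyranone ring C (O1, C2=O, C3–H, C4), with a 3,4-dimethoxyphenyl ring B joined to C4 by an aryl–alkenyl single bond. Ring A carries oxygen on four of its six carbons in a 1,2,3,5 pattern: the lactone oxygen O1 on C8a, a free hydroxyl on C8, methoxy groups on C7 and C5, and its only hydrogen on C6. The C4–C1' axis is twisted by the peri C5 methoxy group but is not configurationally stable, because ring B has no ortho substituent. Fragile points are the lactone (opened by hydroxide or alkoxide), the C8 hydroxyl (with the para C5 methoxy group it forms an easily oxidised hydroquinone monoether), and the four aryl methyl ethers (sensitive to strong Lewis acids). The real difficulty is regiochemical: O1 and the C8 hydroxyl form a catechol pair that must be told apart, and the crowded C4–C4a bond must be made at the one ring A carbon lying between O1 and the C5 methoxy group. The key step exploits the fact that C4a is the only hydrogen-bearing ring A carbon ortho to O1 and is also para to the C7 oxygen and ortho to the C5 oxygen. An acyl chain hung on O1 therefore delivers an electrophilic carbon exactly there, while the C8 oxygen is carried as a formyl group that blocks the other ortho position.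

## Logic of the disconnections

**9 to 7 (through 8).** The C8–O bond is cut: the hydroxyl is read as the result of an oxygen insertion into the C8–CHO bond of 7, followed by loss of the formyl carbon from 8. A formyl group is inert to acylation and to π-acid catalysis, so the second catechol oxygen never has to exist as a hydroxyl while ring C is built, and it occupies the ortho position that must not react. The gain is that no protecting group is needed and no catechol has to be differentiated. The forward step demands migration of the aryl carbon (not hydride) in the peracid adduct, no oxidation of the C3=C4 bond or ring B, and cleavage of the formate in 8 without opening the lactone.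

**7 to 6.** The C4–C4a bond is cut, which opens ring C at a carbon–carbon bond and keeps the O1–C2 ester as a tether. This is the most congested bond of the target, and cutting it turns the fused, 4-arylated bicycle into an open-chain ester with the same atoms (the forward step is an isomerisation). The forward step demands 6-endo-dig attack on the alkyne carbon that bears ring B, by the single free ring carbon ortho to the ester oxygen.

**6 to 4 and 5.** The O1–C2 ester bond is cut. This divides the molecule into two pieces of similar size, one of them commercial. The forward step demands acylation of a hydrogen-bonded, flanked phenol in the presence of its own aldehyde and of an ynoate that can accept nucleophiles.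

**4 to 1 (through 2 and 3).** The C2–C3 bond is cut and the carboxyl carbon is returned to carbon dioxide. The forward step demands clean deprotonation of the alkyne C–H without ring metalation.

## Other disconnections considered

**Alternative 1:** Cut C4–C4a and O1–C2 together (Pechmann condensation). The forward step is acid-mediated condensation of 3,5-dimethoxybenzene-1,2-diol A1 with ethyl 3-(3,4-dimethoxyphenyl)-3-oxopropanoate A2, giving 9 directly. This is the route that comes to mind first. It is not preferred for three reasons:
- A1 is an electron-rich catechol that oxidises readily to the ortho-quinone, and it would itself have to be made by oxidising 5.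
- A1 offers two hydroxyls and two nucleophilic ring carbons, and only one pairing leads to 9.
- The ketone of A2 is deactivated by the para-methoxy group, so hot strong acid is expected to be needed, which puts the catechol and the methyl ethers at risk.

The chosen plan fixes the pairing by a tether, hides the second hydroxyl as an aldehyde, and runs under neutral conditions.

**Alternative 2:** Cut C4–C1' (Suzuki–Miyaura coupling). The forward step couples 8-(benzyloxy)-5,7-dimethoxy-2-oxo-2H-chromen-4-yl trifluoromethanesulfonate A3 with (3,4-dimethoxyphenyl)boronic acid A4 to give 8-(benzyloxy)-4-(3,4-dimethoxyphenyl)-5,7-dimethoxy-2H-chromen-2-one A5, followed by debenzylation. It is not preferred because the difficulty is only moved into the preparation of A3. That needs a 4-hydroxycoumarin with the full ring A pattern, hence C-acylation of a differentiated, protected catechol, and is estimated at six or more steps. The coupling also takes place next to the peri C5 methoxy group, and a protecting group is needed throughout.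

**Alternative 3:** Cut O1–C2 and C2–C3, with the carbonyl carbon coming from carbon dioxide. The forward step is alkenyl C–H carboxylation and lactonisation of 2-(benzyloxy)-6-[1-(3,4-dimethoxyphenyl)ethenyl]-3,5-dimethoxyphenol A6 with Pd(OAc)2, Cs2CO3 and CO2, giving A5, followed by debenzylation. This is an unconventional and attractive one-carbon annulation. It is not preferred because it forms only the two bonds to C2 and leaves the hard C4–C4a connection to the synthesis of A6. That synthesis needs a regiochemically ambiguous aroylation, methylenation of a doubly ortho-substituted benzophenone, and a protecting group. The six-membered palladacycle would also have to form with the alkene held out of plane by the C5 methoxy group and ring B.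

Key step: step 3

## Route

Step 1
Reactants: 1 4-ethynyl-1,2-dimethoxybenzene
Product: 4 3-(3,4-dimethoxyphenyl)prop-2-ynoic acid, via lithium arylacetylide 2 (not isolated), via lithium arylpropiolate 3 (not isolated)
Conditions: n-BuLi, THF, −78 °C; CO2, −78 °C → rt; aq. HCl
Reagents that add atoms: carbon dioxide, O=C=O
Why: Deprotonation of the terminal alkyne (the most acidic C–H bond present) gives acetylide 2, carboxylation with CO2 gives carboxylate 3, and acidification frees 4; this is standard acetylide carboxylation, and one equivalent of base at −78 °C should not metalate the ring.

Step 2
Reactants: 4 3-(3,4-dimethoxyphenyl)prop-2-ynoic acid; 5 2-hydroxy-4,6-dimethoxybenzaldehyde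
Product: 6 2-formyl-3,5-dimethoxyphenyl 3-(3,4-dimethoxyphenyl)prop-2-ynoate
Conditions: DCC, DMAP (cat.), CH2Cl2, 0 °C → rt
Reagents that add atoms: none
Why: Steglich esterification: carbodiimide activation of 4 and DMAP-mediated acyl transfer to the phenol of 5, with the aldehyde as a spectator and no α-hydrogen in the acid; low temperature and a small DMAP loading should limit conjugate addition of the catalyst to the ynoate.

Step 3
Reactants: 6 2-formyl-3,5-dimethoxyphenyl 3-(3,4-dimethoxyphenyl)prop-2-ynoate
Product: 7 4-(3,4-dimethoxyphenyl)-5,7-dimethoxy-2-oxo-2H-chromene-8-carbaldehyde
Conditions: Ph3PAuNTf2 (5 mol %), ClCH2CH2Cl, 4 Å MS, rt → 60 °C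
Reagents that add atoms: none
Why: Cationic monovalent gold binds the alkyne of 6 and makes its β-carbon (the one bearing ring B) electrophilic; the ring carbon ortho to the ester oxygen attacks it anti to gold, the arenium ion loses its proton, and protodeauration of the vinylgold species releases 7 and the catalyst. The closest known reaction type is the intramolecular hydroarylation of aryl alkynoates to coumarins under cationic gold or Pd(OAc)2/CF3CO2H catalysis. Ring C is closed in the 6-endo-dig mode at the C4–C4a carbon–carbon bond, the O1–C2 ester bond being already in place; no stereocentre is formed. Endo closure is favoured over 5-exo closure by the polarisation of the ynoate: positive charge builds at the β-carbon, where the para-methoxy group of ring B stabilises it, and not at the α-carbon next to the carbonyl group. Site selectivity comes from the substrate: the tether reaches only the two ortho positions, one is blocked by the formyl group, and the free one is para to one methoxy group, ortho to the other and only meta to the formyl group, so the arenium charge rests on three oxygen-bearing carbons. Ipso attack to a spirocycle is not expected, because no donor stands para to the ipso carbon. The medium is neutral and non-nucleophilic, so the activated aryl ester, the aldehyde and the four methyl ethers should survive.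

Step 4
Reactants: 7 4-(3,4-dimethoxyphenyl)-5,7-dimethoxy-2-oxo-2H-chromene-8-carbaldehyde
Product: 9 8-hydroxy-4-(3,4-dimethoxyphenyl)-5,7-dimethoxy-2H-chromen-2-one (target), via aryl formate 8 (not isolated)
Conditions: mCPBA, CH2Cl2, 0 °C → rt; aq. Na2S2O3/NaHCO3 wash; then HCl (cat.), MeOH, rt
Reagents that add atoms: 3-chloroperoxybenzoic acid (mCPBA), O=C(OO)c1cccc(Cl)c1
Why: Baeyer–Villiger oxidation of an electron-rich aryl aldehyde (Dakin-type): in the tetrahedral peracid adduct the aryl carbon C8, activated by the ortho C7 and para C5 methoxy groups, should migrate in preference to hydride and give formate 8. Acid-catalysed methanolysis then frees the phenol as methyl formate under conditions that keep the lactone closed; the peracid is destroyed before the phenol is liberated, so the hydroquinone monoether unit of 9 does not meet the oxidant.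

## Compound list

1 | 4-ethynyl-1,2-dimethoxybenzene | C#Cc1ccc(OC)c(OC)c1 | starting material
2 | lithium (3,4-dimethoxyphenyl)acetylide | [Li]C#Cc1ccc(OC)c(OC)c1 | intermediate (not isolated)
3 | lithium 3-(3,4-dimethoxyphenyl)prop-2-ynoate | [Li+].[O-]C(=O)C#Cc1ccc(OC)c(OC)c1 | intermediate (not isolated)
4 | 3-(3,4-dimethoxyphenyl)prop-2-ynoic acid | OC(=O)C#Cc1ccc(OC)c(OC)c1 | intermediate
5 | 2-hydroxy-4,6-dimethoxybenzaldehyde | COc1cc(O)c(C=O)c(OC)c1 | starting material
6 | 2-formyl-3,5-dimethoxyphenyl 3-(3,4-dimethoxyphenyl)prop-2-ynoate | COc1cc(OC)c(C=O)c(OC(=O)C#Cc2ccc(OC)c(OC)c2)c1 | intermediate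
7 | 4-(3,4-dimethoxyphenyl)-5,7-dimethoxy-2-oxo-2H-chromene-8-carbaldehyde | COc1ccc(-c2cc(=O)oc3c(C=O)c(OC)cc(OC)c23)cc1OC | intermediate
8 | 4-(3,4-dimethoxyphenyl)-5,7-dimethoxy-2-oxo-2H-chromen-8-yl formate | COc1ccc(-c2cc(=O)oc3c(OC=O)c(OC)cc(OC)c23)cc1OC | intermediate (not isolated)
9 | 8-hydroxy-4-(3,4-dimethoxyphenyl)-5,7-dimethoxy-2H-chromen-2-one | COc1ccc(-c2cc(=O)oc3c(O)c(OC)cc(OC)c23)cc1OC | target

## Step count and risk

Total step count: 4. Longest linear sequence: 4 steps (1 → 4 → 6 → 7 → 9); 5 enters at step 2.

**Step 3 (key step).** The most likely failures are three: hydration of the gold-activated ynoate by traces of water; cleavage of the activated aryl ester; and slow ring closure, because the ester must adopt its less favoured s-trans conformation and the new bond forms next to a methoxy group, while the aldehyde can tie up the catalyst. The fallback replaces the alkyne isomerisation by cationic alkene arylation followed by dehydrogenation. It sets out from 5, which is esterified (DCC, DMAP) with commercial (E)-3,4-dimethoxycinnamic acid to give 2-formyl-3,5-dimethoxyphenyl (E)-3-(3,4-dimethoxyphenyl)prop-2-enoate F1. In CF3CO2H the benzylic cation stabilised by ring B should undergo intramolecular Friedel–Crafts alkylation at the same ortho carbon, giving racemic 4-(3,4-dimethoxyphenyl)-5,7-dimethoxy-2-oxo-3,4-dihydro-2H-chromene-8-carbaldehyde F2. Dehydrogenation with DDQ in dioxane at reflux then returns to the route at 7.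

**Step 2.** What may go wrong is conjugate addition of DMAP to the ynoate followed by aldol-type closure of the resulting allenolate on the ortho formyl group. Sluggish acylation of the chelated, flanked phenol with rearrangement of the activated acid to the N-acylurea, and hydrolysis of the activated ester during purification, are further risks. The fallback avoids any aryl ester. It sets out from acetylide 2 (generated from 1 as in step 1), which is trapped with ethyl chloroformate to give ethyl 3-(3,4-dimethoxyphenyl)prop-2-ynoate F3. Intermolecular hydroarylation of 5 with F3 under Pd(OAc)2 (cat.) in CF3CO2H/CH2Cl2 at rt should give the trans-addition product ethyl (Z)-3-(3,4-dimethoxyphenyl)-3-(3-formyl-2-hydroxy-4,6-dimethoxyphenyl)prop-2-enoate F4. In F4 the phenol and the ester are cis, so it should lactonise in the flask with loss of ethanol and return to the route at 7. The price is regiochemical: attack at C5 of 5, between the two methoxy groups, competes and gives an adduct that cannot lactonise and must be separated.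

**Step 4.** What may go wrong is over-oxidation: attack of the peracid on the electron-rich, styrene-like C3=C4 bond or on ring A, or oxidation of the liberated para-methoxyphenol towards a 5,8-quinone if oxidant is still present; hydride migration to the carboxylic acid is a lesser risk. The fallback moves the oxygenation ahead of ring closure. It sets out from 6, which has no coumarin double bond and an ynoate inert to peracid; mCPBA in CH2Cl2 should give 2-(formyloxy)-3,5-dimethoxyphenyl 3-(3,4-dimethoxyphenyl)prop-2-ynoate F5, which is isolated. As a catechol diester, F5 has no free hydroxyl and cannot undergo acyl migration. Gold-catalysed ring closure as in step 3 then returns to the route at 8, and acid methanolysis of 8 gives 9 with no oxidant present.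

## Further compounds

F1 | step 3 | 2-formyl-3,5-dimethoxyphenyl (E)-3-(3,4-dimethoxyphenyl)prop-2-enoate | COc1cc(OC)c(C=O)c(OC(=O)/C=C/c2ccc(OC)c(OC)c2)c1
F2 | step 3 | 4-(3,4-dimethoxyphenyl)-5,7-dimethoxy-2-oxo-3,4-dihydro-2H-chromene-8-carbaldehyde (racemic) | COc1ccc(C2CC(=O)Oc3c(C=O)c(OC)cc(OC)c32)cc1OC
F3 | step 2 | ethyl 3-(3,4-dimethoxyphenyl)prop-2-ynoate | CCOC(=O)C#Cc1ccc(OC)c(OC)c1
F4 | step 2 | ethyl (Z)-3-(3,4-dimethoxyphenyl)-3-(3-formyl-2-hydroxy-4,6-dimethoxyphenyl)prop-2-enoate | CCOC(=O)/C=C(/c1ccc(OC)c(OC)c1)c1c(OC)cc(OC)c(C=O)c1O
F5 | step 4 | 2-(formyloxy)-3,5-dimethoxyphenyl 3-(3,4-dimethoxyphenyl)prop-2-ynoate | COc1cc(OC)c(OC=O)c(OC(=O)C#Cc2ccc(OC)c(OC)c2)c1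
A1 | alternative 1 | 3,5-dimethoxybenzene-1,2-diol | COc1cc(O)c(O)c(OC)c1
A2 | alternative 1 | ethyl 3-(3,4-dimethoxyphenyl)-3-oxopropanoate | CCOC(=O)CC(=O)c1ccc(OC)c(OC)c1
A3 | alternative 2 | 8-(benzyloxy)-5,7-dimethoxy-2-oxo-2H-chromen-4-yl trifluoromethanesulfonate | COc1cc(OC)c2c(OS(=O)(=O)C(F)(F)F)cc(=O)oc2c1OCc1ccccc1
A4 | alternative 2 | (3,4-dimethoxyphenyl)boronic acid | COc1ccc(B(O)O)cc1OC
A5 | alternative 2 | 8-(benzyloxy)-4-(3,4-dimethoxyphenyl)-5,7-dimethoxy-2H-chromen-2-one | COc1ccc(-c2cc(=O)oc3c(OCc4ccccc4)c(OC)cc(OC)c23)cc1OC
A6 | alternative 3 | 2-(benzyloxy)-6-[1-(3,4-dimethoxyphenyl)ethenyl]-3,5-dimethoxyphenol | C=C(c1ccc(OC)c(OC)c1)c1c(OC)cc(OC)c(OCc2ccccc2)c1O
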